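Remark on the chemistry: the target 25 is (2S,3R,4R), with C2-methyl/C3-formyl trans and C3-formyl/C4-arm trans; lactone 10 (5S,6S, trans) and adduct 15 (4R,5S,6S) carry the same configurations, so no descriptor needed correction.
Remark on the chemistry: the C3 hydroxymethyl group is carried as a benzyl ether and not a 4-methoxybenzyl ether, because step 7 runs in acidic methanol, where a freed alcohol could itself close on the formyl carbon or on the arm ester, and because benzyl chloromethyl ether is commercial whereas its 4-methoxy analogue is not.
Remark on the chemistry: the tert-butyl ester of 15 is not expected to survive methanolic HCl, so it is deliberately exchanged for a methyl ester in step 7, and the two methyl esters of 17 are distinguished by intrinsic reactivity in step 8.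

## Structural features

The target is a 3,4-dihydro-2H-pyran (ring A: O1, C2 to C6) whose C5=C6 double bond carries a methyl ester on C5, so that O1–C6=C5–C=O is a vinylogous carbonate. Three contiguous stereocentres lie on the saturated half: C2 (methyl, S), C3 (formyl, R) and C4 (CH2CO2R arm, R). Methyl and formyl are trans and formyl and arm are trans, so methyl and arm are cis and all three can be pseudo-equatorial. The arm is the ester of 2-(3,4-dihydroxyphenyl)ethanol, which brings a catechol (ring B) and a second ester that must be told apart from the ring ester. The fragile points are three: the C3 aldehyde is β to O1 and under base can expel the formyl-ester enolate by E1cB ring opening, which destroys C2 and C3; the enol ether hydrates in aqueous acid; the catechol does not tolerate oxidants. The real difficulty is to set C4 relative to C2 and C3 and to reveal aldehyde and catechol last, without base. The key step exploits the fact that C4, C5 and the carboxyl carbon on C5 become the β-carbon, α-carbon and carbonyl of a δ-lactone once that carboxyl carbon is tied to O1 (ring O1–C2–C3–C4–C5–C=O), with C6 as a formyl group on the α-carbon. Conjugate addition at C4 and formylation at C5 then build the skeleton on a rigid template that already holds C2 and C3.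

## Logic of the disconnections

25 ⇒ 24. The two phenolic O–H groups are replaced by O–Si bonds. A free catechol would not survive the oxidation that creates the aldehyde, so it is unmasked in the last step. Nothing is gained in skeleton; the gain is that the oxidation becomes feasible. The demand is a non-basic desilylation, since the β-alkoxy aldehyde opens by loss of O1 under base.

24 ⇒ 23 ⇒ 22. The C3 formyl group is taken back to a hydroxymethyl group and that to its benzyl ether (benzylic C–O bond). The aldehyde is the most sensitive function, so all earlier chemistry is done on an ether that can neither epimerise nor eliminate. The demand is a debenzylation that spares C5=C6 and the aryl silyl ethers, followed at once by a base-free oxidation.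

22 ⇒ 18 + 21, and 21 ⇒ 20 ⇒ 19. The acyl C–O bond of the arm ester is cut. This is the convergent cut that removes ring B and leaves an acid. The demand on 18 is a free arm acid beside an intact ring ester. The demand on 21 is a free primary hydroxyl beside masked phenols, met by cleaving one of the three O–Si bonds of 20 selectively.

18 ⇒ 17. The O–CH3 bond of the arm ester is the only change. The cut is made here because the two esters of 17 differ electronically: one is saturated, the other a vinylogous carbonate. The demand is a hydrolysis that touches only the saturated ester.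

17 ⇒ 16 ⇒ 15. The O1–C6 bond is cut (through acetal 16) and O1 is reconnected to the carboxyl carbon on C5; the arm ester returns to its tert-butyl form. This hides the acid-sensitive enol ether in a saturated lactone and turns ring A into a conformationally defined template. The demand is that the C3 ether and the ring stereocentres tolerate acidic alcoholysis, and that the ester exchange on the arm runs to completion.

15 ⇒ 10 + 11 + 12 (through 13 and 14). The C4–CH2 and C5–C6 bonds are cut. Two C–C bonds and one stereocentre disappear in one operation, leaving a lactone with two stereocentres and two simple esters. The demand is attack at C4 anti to the C3 substituent, 1,4 rather than 1,2 addition, and capture of the enolate at carbon before proton transfer.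

10 ⇒ 9 ⇒ 8 ⇒ 6 + 7. The lactone acyl–O1 bond is cut, then the C4=C5 double bond. The ring becomes an acyclic aldehyde plus a two-carbon phosphonate. The demand is Z geometry (only the Z ester can lactonise) and retention of the α-stereocentre of 6.

6 ⇒ 5 ⇒ 4 ⇒ 1 + 2 (through 3). After oxidation-level and protecting-group changes, the C3–CH2O bond is cut. Both stereocentres of 10 then derive from the single stereocentre of 1. The demand is anti-selective C-alkylation of the dianion 3.

## Other disconnections considered

Alternative 1: The cut is O1–C6, with ring A read as the product of an oxidative furan ring expansion. In the forward sense the (S)-furyl carbinol A1 would undergo an Achmatowicz rearrangement with electrophilic bromine in aqueous THF, the carbinol oxygen capturing the unmasked aldehyde carbon to give the pyranone lactol A2. In its favour: the ring-forming step is robust, C2 comes from an easily resolved or asymmetrically reduced carbinol, and the key step has no facial-selectivity problem; on reliability of the key step itself it is the better of the two plans. Against it: A2 has the wrong functional pattern. It carries a ketone at C3 that needs one-carbon homologation to CH–CHO, a tetrasubstituted C4=C5 alkene that must be reduced with control at C4, and a C6 lactol that must then be dehydrated to restore C5=C6. Both C3 and C4 would be set after the key step with no strong controlling element, and the fully substituted furan A1 itself needs a regiodefined multistep preparation. Structurally the chosen plan forms two skeletal bonds and C4 on a template that already fixes C2 and C3, whereas this one forms the ring but none of the hard stereocentres. In step economy it should be clearly longer after the key step.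

Alternative 2: The cut is C4–C5. The acyclic iodoacrylate–enoate A3 would be electrolysed at constant current with NiBr2(bipy) A5 and a sacrificial zinc anode; divalent nickel is reduced to zerovalent nickel, which inserts into the C–I bond, and the vinylnickel adds 6-exo-trig to the (E)-enoate to give A4. In its favour: the arm ester with its protected catechol is in place before ring closure, the two esters are differentiated from the start, no rearrangement or ester exchange is needed, and the conditions are neutral; on ester differentiation and on steps after the key step (three, against eight here) it is the better plan. C4 would be set by a chair-like closure with the C2 and C3 substituents equatorial, which is substrate control from C3 of the same kind as in the chosen plan, so the two are equal on that point. Against it: the vinylnickel carries an alkoxy group on the adjacent carbon, so β-alkoxide elimination and simple protodehalogenation compete with cyclisation. A3 needs the same chiral hydroxy fragment plus O-vinylation, α-iodination and an E-olefination with a phosphonate bearing the aryl ester, so the steps before the key step outnumber those saved after it. The key step also needs electrochemical equipment and is harder to scale. Overall the step count should be comparable and the risk in the key step higher.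

Alternative 3: The cuts are O1–C2 and C3–C4. The formylglutaconate A6 and (E)-but-2-enal A7 would be combined under a diarylprolinol silyl ether catalyst: the enol oxygen of A6 adds to the iminium ion (O1–C2), and the resulting enamine carbon adds to the enoate (C3–C4) to give A8, which is the same structure as 24. In its favour: ring A and all three stereocentres would form in one catalytic step from achiral fragments, with C3 already at the aldehyde oxidation level and no protecting group on it; in step economy it is far better than the chosen plan. The all-trans arrangement required is also the one expected to be favoured if the cascade equilibrates. Against it: A6 is an ambident nucleophile, and 1,3-dicarbonyl donors normally attack iminium ions through carbon, which here would lead to a C5-alkylated product and a lactol instead. The oxa-Michael step is reversible, so C2 would not be reliably catalyst-controlled. A6 can cyclise to a 2-pyranone by attack of its enol oxygen on the arm ester. Finally, A8 would be formed in the presence of a secondary amine, the very conditions under which it opens by retro-oxa-Michael reaction. Mechanistically the chosen plan rests on substrate control from fixed stereocentres, this one on catalyst control of a reversible step, which is the less secure basis even though the route would be much shorter.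

Key step: step 6

## Route

Step 1
Reactants: 1 methyl (S)-3-hydroxybutanoate; 2 benzyl chloromethyl ether
Product: 4 methyl (2S,3S)-2-[(benzyloxy)methyl]-3-hydroxybutanoate, via dilithium alkoxide-enolate 3 (not isolated)
Conditions: LiN(iPr)2 (2.2 equiv), THF, −78 → −20 °C; then 2 (1.1 equiv), −78 → −25 °C; aq NH4Cl
Reagents that add atoms: none
Why: Fráter–Seebach alkylation: the chelated dianion 3 is alkylated at carbon on the face opposite the C3 methyl group, giving the anti (2S,3S) product and hence the future trans C2/C3 relationship; the chloromethyl ether is reactive enough to alkylate below −20 °C.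

Step 2
Reactants: 4 methyl (2S,3S)-2-[(benzyloxy)methyl]-3-hydroxybutanoate
Product: 5 methyl (2S,3S)-2-[(benzyloxy)methyl]-3-[(tert-butyldimethylsilyl)oxy]butanoate
Conditions: TBSOTf (1.2 equiv), 2,6-lutidine (2 equiv), CH2Cl2, 0 °C
Reagents that add atoms: tert-butyldimethylsilyl trifluoromethanesulfonate, CC(C)(C)[Si](C)(C)OS(=O)(=O)C(F)(F)F
Why: Silyl ether formation with a silyl triflate and a hindered base; the hydroxyl is masked so that the ester can be reduced and the aldehyde olefinated without retro-aldol or hemiacetal formation, and no stereocentre is touched.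

Step 3
Reactants: 5 methyl (2S,3S)-2-[(benzyloxy)methyl]-3-[(tert-butyldimethylsilyl)oxy]butanoate
Product: 6 (2S,3S)-2-[(benzyloxy)methyl]-3-[(tert-butyldimethylsilyl)oxy]butanal
Conditions: i-Bu2AlH (1.1 equiv), CH2Cl2, −78 °C; MeOH, then aq potassium sodium tartrate
Reagents that add atoms: none
Why: Partial reduction of an ester: at −78 °C the tetrahedral aluminium alkoxide, stabilised by chelation to the neighbouring ether oxygens, should persist until the quench and then release the aldehyde; 6 is used at once without chromatography to protect its α-stereocentre.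

Step 4
Reactants: 6 (2S,3S)-2-[(benzyloxy)methyl]-3-[(tert-butyldimethylsilyl)oxy]butanal; 7 methyl 2-[bis(2,2,2-trifluoroethoxy)phosphoryl]acetate
Product: 8 methyl (2Z,4S,5S)-4-[(benzyloxy)methyl]-5-[(tert-butyldimethylsilyl)oxy]hex-2-enoate
Conditions: 7 (1.2 equiv), KN(SiMe3)2 (1.15 equiv), 18-crown-6 (3 equiv), THF, −78 °C; then 6
Reagents that add atoms: none
Why: Still–Gennari variant of the Horner–Wadsworth–Emmons reaction: with the trifluoroethyl phosphonate and a dissociated potassium anion the adduct eliminates faster than it equilibrates, which should give the Z enoate required for ring closure; the low temperature and non-nucleophilic base protect the α-stereocentre of 6.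

Step 5
Reactants: 8 methyl (2Z,4S,5S)-4-[(benzyloxy)methyl]-5-[(tert-butyldimethylsilyl)oxy]hex-2-enoate
Product: 10 (5S,6S)-5-[(benzyloxy)methyl]-6-methyl-5,6-dihydro-2H-pyran-2-one, via hydroxy Z-enoate 9 (not isolated)
Conditions: 48% aq HF, MeCN, 0 °C → rt
Reagents that add atoms: none
Why: Acidic desilylation frees the hydroxyl of 9, which the Z double bond holds next to the ester, so that acid-catalysed lactonisation (6-exo-trig at the carbonyl) should follow in the same flask; the benzyl ether is inert to HF and both stereocentres are untouched.

Step 6
Reactants: 10 (5S,6S)-5-[(benzyloxy)methyl]-6-methyl-5,6-dihydro-2H-pyran-2-one; 11 tert-butyl acetate; 12 ethyl formate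
Product: 15 tert-butyl 2-[(3Z,4R,5S,6S)-5-[(benzyloxy)methyl]-3-(hydroxymethylidene)-6-methyl-2-oxooxan-4-yl]acetate, via lithium ester enolate 13 (not isolated), via lithium lactone enolate 14 (not isolated)
Conditions: LiN(iPr)2 (1.1 equiv), 11 (1.15 equiv), THF, −78 °C; 10, −78 °C; cannulate into 12 (8 equiv), THF, −78 → −20 °C; AcOH, aq NH4Cl
Reagents that add atoms: none
Why: This is a tandem Michael addition/enolate C-acylation (Michael–Claisen three-component coupling), a known reaction type for α,β-unsaturated lactones. Enolate 13 adds 1,4 to the β-carbon of 10 to give lactone enolate 14 regiospecifically; 14 attacks the formate 12 at carbon, ethoxide leaves, and the α-formyl lactone is held as its chelated lithium enolate until acidification releases the hydrogen-bonded enol 15. No ring is closed; the two bonds formed are C4–CH2 and C5–C6 in target numbering. The single new stereocentre, C4, is set by substrate control: the nucleophile approaches anti to the adjacent benzyloxymethyl group of the half-chair, as in additions to 4-substituted cyclohexenones and 5-substituted dihydropyranones, so the arm ends trans to that group and cis to the ring methyl, the all-equatorial arrangement. The step needs 1,4 over 1,2 attack, which the hindered, soft tert-butyl ester enolate and the ester-type acceptor at −78 °C should secure. It needs face selectivity, which rests on the vicinal substituent outweighing the weaker opposite preference of the remote methyl group. It needs C-formylation without proton scrambling, which inverse addition to excess formate and the low acidity and low electrophilicity of the tert-butyl ester should secure. The geometry of the hydroxymethylidene group is immaterial, because that carbon becomes C6 of the enol ether.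

Step 7
Reactants: 15 tert-butyl 2-[(3Z,4R,5S,6S)-5-[(benzyloxy)methyl]-3-(hydroxymethylidene)-6-methyl-2-oxooxan-4-yl]acetate
Product: 17 methyl (2S,3S,4R)-3-[(benzyloxy)methyl]-4-(2-methoxy-2-oxoethyl)-2-methyl-3,4-dihydro-2H-pyran-5-carboxylate, via cyclic methyl acetal 16 (not isolated)
Conditions: 1.25 M HCl in MeOH, rt → 45 °C; concentrate; TsOH·H2O (5 mol %), toluene, 90 °C
Reagents that add atoms: methanol, CO
Why: Korte rearrangement of an α-formyl lactone: acid-catalysed methanolysis opens the lactone to the methyl ester, the freed hydroxyl closes on the formyl carbon (6-exo-trig on the oxocarbenium ion, O1 staying on C2 so that C2 keeps its configuration) to give acetal 16, and loss of methanol under TsOH gives the conjugated enol ether. In the same medium the tert-butyl ester is cleaved and re-esterified (Fischer esterification) to the methyl ester, as intended; C4 is not epimerisable and the benzyl ether is acid-stable.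

Step 8
Reactants: 17 methyl (2S,3S,4R)-3-[(benzyloxy)methyl]-4-(2-methoxy-2-oxoethyl)-2-methyl-3,4-dihydro-2H-pyran-5-carboxylate
Product: 18 2-[(2S,3S,4R)-3-[(benzyloxy)methyl]-5-(methoxycarbonyl)-2-methyl-3,4-dihydro-2H-pyran-4-yl]acetic acid
Conditions: LiOH·H2O (1.3 equiv), THF/H2O (3:1), 0 °C; then 1 M HCl to pH 3
Reagents that add atoms: lithium hydroxide, [Li+].[OH-]
Why: Chemoselective saponification: the ring ester is a vinylogous carbonate deactivated by donation from O1 through C5=C6, so hydroxide should attack only the saturated arm ester at 0 °C, the same discrimination that operates in alkaline hydrolysis of the natural secoiridoid esters. No stereocentre is acidic under these conditions.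

Step 9
Reactants: 19 hydroxytyrosol
Product: 20 tert-butyl(2-{3,4-bis[(tert-butyldimethylsilyl)oxy]phenyl}ethoxy)dimethylsilane
Conditions: TBSCl (3.6 equiv), imidazole (7 equiv), DMF, rt
Reagents that add atoms: tert-butyldimethylsilyl chloride, CC(C)(C)[Si](C)(C)Cl
Why: Exhaustive silylation of all three hydroxyls with a silyl chloride and imidazole; full protection avoids any selectivity question at this stage.

Step 10
Reactants: 20 tert-butyl(2-{3,4-bis[(tert-butyldimethylsilyl)oxy]phenyl}ethoxy)dimethylsilane
Product: 21 2-{3,4-bis[(tert-butyldimethylsilyl)oxy]phenyl}ethan-1-ol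
Conditions: camphorsulfonic acid (0.1 equiv), MeOH/CH2Cl2 (1:1), 0 °C
Reagents that add atoms: none
Why: Acid-catalysed methanolysis should remove the primary alkyl silyl ether much faster than the aryl silyl ethers, whose oxygen is less basic and harder to protonate, leaving the primary alcohol free for coupling.

Step 11
Reactants: 18 2-[(2S,3S,4R)-3-[(benzyloxy)methyl]-5-(methoxycarbonyl)-2-methyl-3,4-dihydro-2H-pyran-4-yl]acetic acid; 21 2-{3,4-bis[(tert-butyldimethylsilyl)oxy]phenyl}ethan-1-ol
Product: 22 methyl (2S,3S,4R)-3-[(benzyloxy)methyl]-4-[2-(2-{3,4-bis[(tert-butyldimethylsilyl)oxy]phenyl}ethoxy)-2-oxoethyl]-2-methyl-3,4-dihydro-2H-pyran-5-carboxylate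
Conditions: EDC·HCl (1.5 equiv), DMAP (0.2 equiv), CH2Cl2, 0 °C → rt
Reagents that add atoms: none
Why: Steglich esterification: the carbodiimide activates 18 as its O-acylisourea and DMAP transfers the acyl group to the primary alcohol 21; no aldehyde is present yet, so the basic catalyst is harmless, and the ring ester and stereocentres are untouched.

Step 12
Reactants: 22 methyl (2S,3S,4R)-3-[(benzyloxy)methyl]-4-[2-(2-{3,4-bis[(tert-butyldimethylsilyl)oxy]phenyl}ethoxy)-2-oxoethyl]-2-methyl-3,4-dihydro-2H-pyran-5-carboxylate
Product: 23 methyl (2S,3S,4R)-4-[2-(2-{3,4-bis[(tert-butyldimethylsilyl)oxy]phenyl}ethoxy)-2-oxoethyl]-3-(hydroxymethyl)-2-methyl-3,4-dihydro-2H-pyran-5-carboxylate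
Conditions: H2 (1 atm), 10% Pd/C, EtOAc, rt
Reagents that add atoms: none
Why: Hydrogenolysis of the benzyl ether; the push–pull trisubstituted enol ether double bond, the aryl silyl ethers and the homobenzylic ester should not be reduced at 1 atm in a neutral solvent, and 23 is oxidised without delay so that the free alcohol cannot lactonise onto the arm ester.

Step 13
Reactants: 23 methyl (2S,3S,4R)-4-[2-(2-{3,4-bis[(tert-butyldimethylsilyl)oxy]phenyl}ethoxy)-2-oxoethyl]-3-(hydroxymethyl)-2-methyl-3,4-dihydro-2H-pyran-5-carboxylate
Product: 24 methyl (2S,3R,4R)-4-[2-(2-{3,4-bis[(tert-butyldimethylsilyl)oxy]phenyl}ethoxy)-2-oxoethyl]-3-formyl-2-methyl-3,4-dihydro-2H-pyran-5-carboxylate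
Conditions: Dess–Martin periodinane (1.3 equiv), CH2Cl2, 0 °C → rt; aq Na2S2O3/NaHCO3 wash
Reagents that add atoms: none
Why: Dess–Martin oxidation of the primary alcohol to the aldehyde without base, which avoids β-elimination of O1 from the new β-alkoxy aldehyde; C3 already has the trans,trans arrangement, expected to be the more stable one.

Step 14
Reactants: 24 methyl (2S,3R,4R)-4-[2-(2-{3,4-bis[(tert-butyldimethylsilyl)oxy]phenyl}ethoxy)-2-oxoethyl]-3-formyl-2-methyl-3,4-dihydro-2H-pyran-5-carboxylate
Product: 25 methyl (2S,3R,4R)-4-{2-[2-(3,4-dihydroxyphenyl)ethoxy]-2-oxoethyl}-3-formyl-2-methyl-3,4-dihydro-2H-pyran-5-carboxylate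
Conditions: HF·pyridine (excess), pyridine, THF, 0 °C → rt; pH 7 phosphate buffer work-up
Reagents that add atoms: none
Why: Fluoride cleavage of the two aryl silyl ethers in a weakly acidic buffered medium, which should leave the aldehyde, the enol ether ester and the arm ester intact and should not open the ring; neutral work-up gives the target.

## Compound list

1 | methyl (S)-3-hydroxybutanoate | C[C@H](O)CC(=O)OC | starting material
2 | benzyl chloromethyl ether | ClCOCc1ccccc1 | starting material
3 | dilithium alkoxide-enolate of 1, dilithium (3S)-1-methoxybut-1-ene-1,3-diolate | C[C@H](O[Li])C=C(O[Li])OC | intermediate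
4 | methyl (2S,3S)-2-[(benzyloxy)methyl]-3-hydroxybutanoate | COC(=O)[C@@H](COCc1ccccc1)[C@H](C)O | intermediate
5 | methyl (2S,3S)-2-[(benzyloxy)methyl]-3-[(tert-butyldimethylsilyl)oxy]butanoate | COC(=O)[C@@H](COCc1ccccc1)[C@H](C)O[Si](C)(C)C(C)(C)C | intermediate
6 | (2S,3S)-2-[(benzyloxy)methyl]-3-[(tert-butyldimethylsilyl)oxy]butanal | O=C[C@@H](COCc1ccccc1)[C@H](C)O[Si](C)(C)C(C)(C)C | intermediate
7 | methyl 2-[bis(2,2,2-trifluoroethoxy)phosphoryl]acetate | COC(=O)CP(=O)(OCC(F)(F)F)OCC(F)(F)F | starting material
8 | methyl (2Z,4S,5S)-4-[(benzyloxy)methyl]-5-[(tert-butyldimethylsilyl)oxy]hex-2-enoate | COC(=O)/C=C\[C@@H](COCc1ccccc1)[C@H](C)O[Si](C)(C)C(C)(C)C | intermediate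
9 | methyl (2Z,4S,5S)-4-[(benzyloxy)methyl]-5-hydroxyhex-2-enoate | COC(=O)/C=C\[C@@H](COCc1ccccc1)[C@H](C)O | intermediate
10 | (5S,6S)-5-[(benzyloxy)methyl]-6-methyl-5,6-dihydro-2H-pyran-2-one | O=C1C=C[C@@H](COCc2ccccc2)[C@H](C)O1 | intermediate
11 | tert-butyl acetate | CC(=O)OC(C)(C)C | starting material
12 | ethyl formate | CCOC=O | starting material
13 | lithium 1-tert-butoxyethenolate (lithium enolate of 11) | C=C(O[Li])OC(C)(C)C | intermediate
14 | lithium enolate of the conjugate adduct, lactone ring 4,5-trans and 5,6-trans, configured as in the SMILES | [Li]OC1=C[C@H](CC(=O)OC(C)(C)C)[C@@H](COCc2ccccc2)[C@H](C)O1 | intermediate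
15 | tert-butyl 2-[(3Z,4R,5S,6S)-5-[(benzyloxy)methyl]-3-(hydroxymethylidene)-6-methyl-2-oxooxan-4-yl]acetate | O=C1/C(=C\O)[C@H](CC(=O)OC(C)(C)C)[C@@H](COCc2ccccc2)[C@H](C)O1 | intermediate
16 | methyl (2S,3S,4R)-3-[(benzyloxy)methyl]-6-methoxy-4-(2-methoxy-2-oxoethyl)-2-methyloxane-5-carboxylate, ring numbered as in the target, mixture at C5 and C6 | COC(=O)C1C(OC)O[C@@H](C)[C@H](COCc2ccccc2)[C@H]1CC(=O)OC | intermediate
17 | methyl (2S,3S,4R)-3-[(benzyloxy)methyl]-4-(2-methoxy-2-oxoethyl)-2-methyl-3,4-dihydro-2H-pyran-5-carboxylate | COC(=O)C1=CO[C@@H](C)[C@H](COCc2ccccc2)[C@H]1CC(=O)OC | intermediate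
18 | 2-[(2S,3S,4R)-3-[(benzyloxy)methyl]-5-(methoxycarbonyl)-2-methyl-3,4-dihydro-2H-pyran-4-yl]acetic acid | COC(=O)C1=CO[C@@H](C)[C@H](COCc2ccccc2)[C@H]1CC(=O)O | intermediate
19 | hydroxytyrosol, 4-(2-hydroxyethyl)benzene-1,2-diol | OCCc1ccc(O)c(O)c1 | starting material
20 | tert-butyl(2-{3,4-bis[(tert-butyldimethylsilyl)oxy]phenyl}ethoxy)dimethylsilane | CC(C)(C)[Si](C)(C)OCCc1ccc(O[Si](C)(C)C(C)(C)C)c(O[Si](C)(C)C(C)(C)C)c1 | intermediate
21 | 2-{3,4-bis[(tert-butyldimethylsilyl)oxy]phenyl}ethan-1-ol | OCCc1ccc(O[Si](C)(C)C(C)(C)C)c(O[Si](C)(C)C(C)(C)C)c1 | intermediate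
22 | methyl (2S,3S,4R)-3-[(benzyloxy)methyl]-4-[2-(2-{3,4-bis[(tert-butyldimethylsilyl)oxy]phenyl}ethoxy)-2-oxoethyl]-2-methyl-3,4-dihydro-2H-pyran-5-carboxylate | COC(=O)C1=CO[C@@H](C)[C@H](COCc2ccccc2)[C@H]1CC(=O)OCCc1ccc(O[Si](C)(C)C(C)(C)C)c(O[Si](C)(C)C(C)(C)C)c1 | intermediate
23 | methyl (2S,3S,4R)-4-[2-(2-{3,4-bis[(tert-butyldimethylsilyl)oxy]phenyl}ethoxy)-2-oxoethyl]-3-(hydroxymethyl)-2-methyl-3,4-dihydro-2H-pyran-5-carboxylate | COC(=O)C1=CO[C@@H](C)[C@H](CO)[C@H]1CC(=O)OCCc1ccc(O[Si](C)(C)C(C)(C)C)c(O[Si](C)(C)C(C)(C)C)c1 | intermediate
24 | methyl (2S,3R,4R)-4-[2-(2-{3,4-bis[(tert-butyldimethylsilyl)oxy]phenyl}ethoxy)-2-oxoethyl]-3-formyl-2-methyl-3,4-dihydro-2H-pyran-5-carboxylate | COC(=O)C1=CO[C@@H](C)[C@H](C=O)[C@H]1CC(=O)OCCc1ccc(O[Si](C)(C)C(C)(C)C)c(O[Si](C)(C)C(C)(C)C)c1 | intermediate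
25 | methyl (2S,3R,4R)-4-{2-[2-(3,4-dihydroxyphenyl)ethoxy]-2-oxoethyl}-3-formyl-2-methyl-3,4-dihydro-2H-pyran-5-carboxylate | COC(=O)C1=CO[C@@H](C)[C@H](C=O)[C@H]1CC(=O)OCCc1ccc(O)c(O)c1 | target

## Step count and least certain steps

Total: 14 steps, 12 on the main line and 2 on the branch that prepares 21. Longest linear sequence: 12 steps (steps 1 to 8 and 11 to 14, from 1 to 25). Once 24 exists, it and 25 must be kept away from amines and other bases throughout.

Step 6 (key step). The most likely failures are attack on the wrong face, because the remote ring methyl of 10 on its own favours the face opposite to the one the vicinal substituent directs to; γ-deprotonation of 10 by the basic enolate, with epimerisation or ring opening to a dienoate; and proton transfer between formylated product and unreacted 14 before capture by 12. Fallback, from 10 and 11, returning at 15: the two bond formations are separated and the conjugate addition is made a Lewis-acid process. Ester 11 would be converted (LiN(iPr)2, TBSCl, THF, −78 °C) to its silyl ketene acetal, tert-butyl[(1-tert-butoxyethenyl)oxy]dimethylsilane F1. Mukaiyama–Michael addition of F1 to 10 (catalytic TBSOTf, CH2Cl2, −78 °C), with no free base present, followed by hydrolytic work-up, would give the saturated lactone tert-butyl 2-[(4R,5S,6S)-5-[(benzyloxy)methyl]-6-methyl-2-oxooxan-4-yl]acetate F2. Formylation of F2 with NaH and 12 in THF should occur at the lactone α-carbon, which is more acidic than the tert-butyl ester α-carbon, and return to 15.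

Step 7. The likely failures are incomplete exchange of the tert-butyl ester, giving mixtures of esters and acid; incomplete loss of methanol from 16; and capture of the freed hydroxyl by the arm carbonyl during the toluene stage. Fallback, from 15, returning at 18 and replacing steps 7 and 8: the arm ester is kept as tert-butyl and the two esters are differentiated by protecting group instead of by reactivity. Rearrangement under weak acid (camphorsulfonic acid 0.1 equiv, MeOH/HC(OMe)3, rt; then pyridinium p-toluenesulfonate, toluene, 80 °C), conditions that should not ionise a tert-butyl ester, would give methyl (2S,3S,4R)-3-[(benzyloxy)methyl]-4-(2-tert-butoxy-2-oxoethyl)-2-methyl-3,4-dihydro-2H-pyran-5-carboxylate F3. Anhydrous TFA in CH2Cl2 at 0 °C would then cleave the tert-butyl ester of F3 and deliver 18; the benzyl ether and the vinylogous carbonate tolerate anhydrous acid.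

Step 1. The likely failures are O-alkylation of the lithium alkoxide by the very reactive chloromethyl ether and erosion of anti selectivity with an electrophile of partial SN1 character. Fallback, from 1, returning at 4: the dianion 3 would be hydroxymethylated with gaseous formaldehyde (THF, −78 → −20 °C), an aldol-type capture with the same facial sense, to give methyl (2S,3S)-3-hydroxy-2-(hydroxymethyl)butanoate F4. Selective benzylation of the primary hydroxyl of F4 through its stannylene acetal (Bu2SnO, toluene, reflux; then BnBr, Bu4NI) would give 4.

Step 4. The likely failures are epimerisation or β-elimination of aldehyde 6 under the basic olefination and insufficient Z selectivity, since an E ester cannot lactonise. Fallback, from 6, returning at 10 and replacing steps 4 and 5: the ring is closed by metathesis, so that alkene geometry is dictated by the ring. Methylenation of 6 (Ph3P=CH2 from Ph3PCH3Br and KN(SiMe3)2, THF, −78 → 0 °C) would give tert-butyl({(2S,3S)-3-[(benzyloxy)methyl]pent-4-en-2-yl}oxy)dimethylsilane F5. Desilylation (Bu4NF, THF) would give (2S,3S)-3-[(benzyloxy)methyl]pent-4-en-2-ol F6. Acylation (acryloyl chloride, iPr2NEt, CH2Cl2, 0 °C) would give (2S,3S)-3-[(benzyloxy)methyl]pent-4-en-2-yl prop-2-enoate F7. Ring-closing metathesis of F7 with the second-generation Grubbs catalyst (CH2Cl2, 40 °C) would give 10.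

Step 12. The likely failures are over-reduction of the C5=C6 enol ether double bond on the palladium surface and lactonisation of the liberated alcohol onto the arm ester with loss of 21. Fallback, from 22, returning at 23: the benzyl ether is cleaved without hydrogen or metal by Lewis-acid debenzylation with BCl3 and pentamethylbenzene as cation scavenger (CH2Cl2, −78 °C), quenched cold with methanol. This leaves the double bond untouched and is expected to spare aryl silyl ethers at that temperature. No new compound is made.

## Further compounds

F1 | step 6 | tert-butyl[(1-tert-butoxyethenyl)oxy]dimethylsilane | C=C(OC(C)(C)C)O[Si](C)(C)C(C)(C)C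
F2 | step 6 | tert-butyl 2-[(4R,5S,6S)-5-[(benzyloxy)methyl]-6-methyl-2-oxooxan-4-yl]acetate | O=C1C[C@H](CC(=O)OC(C)(C)C)[C@@H](COCc2ccccc2)[C@H](C)O1
F3 | step 7 | methyl (2S,3S,4R)-3-[(benzyloxy)methyl]-4-(2-tert-butoxy-2-oxoethyl)-2-methyl-3,4-dihydro-2H-pyran-5-carboxylate | COC(=O)C1=CO[C@@H](C)[C@H](COCc2ccccc2)[C@H]1CC(=O)OC(C)(C)C
F4 | step 1 | methyl (2S,3S)-3-hydroxy-2-(hydroxymethyl)butanoate | COC(=O)[C@@H](CO)[C@H](C)O
F5 | step 4 | tert-butyl({(2S,3S)-3-[(benzyloxy)methyl]pent-4-en-2-yl}oxy)dimethylsilane | C=C[C@@H](COCc1ccccc1)[C@H](C)O[Si](C)(C)C(C)(C)C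
F6 | step 4 | (2S,3S)-3-[(benzyloxy)methyl]pent-4-en-2-ol | C=C[C@@H](COCc1ccccc1)[C@H](C)O
F7 | step 4 | (2S,3S)-3-[(benzyloxy)methyl]pent-4-en-2-yl prop-2-enoate | C=C[C@@H](COCc1ccccc1)[C@H](C)OC(=O)C=C
F0 | step 12 | none | none
A1 | alternative 1 | methyl 4-(2-tert-butoxy-2-oxoethyl)-5-[(1S)-1-hydroxyethyl]furan-3-carboxylate | C[C@H](O)c1occ(C(=O)OC)c1CC(=O)OC(C)(C)C
A2 | alternative 1 | methyl (6S)-4-(2-tert-butoxy-2-oxoethyl)-2-hydroxy-6-methyl-5-oxo-5,6-dihydro-2H-pyran-3-carboxylate, mixture of lactol anomers | C[C@@H]1OC(O)C(C(=O)OC)=C(CC(=O)OC(C)(C)C)C1=O
A3 | alternative 2 | 2-{3,4-bis[(tert-butyldimethylsilyl)oxy]phenyl}ethyl (2E,4S,5S)-5-[(2-iodo-3-methoxy-3-oxoprop-1-en-1-yl)oxy]-4-{[(4-methoxyphenyl)methoxy]methyl}hex-2-enoate | COC(=O)C(I)=CO[C@@H](C)[C@H](COCc1ccc(OC)cc1)/C=C/C(=O)OCCc1ccc(O[Si](C)(C)C(C)(C)C)c(O[Si](C)(C)C(C)(C)C)c1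
A4 | alternative 2 | methyl (2S,3S,4R)-4-[2-(2-{3,4-bis[(tert-butyldimethylsilyl)oxy]phenyl}ethoxy)-2-oxoethyl]-3-{[(4-methoxyphenyl)methoxy]methyl}-2-methyl-3,4-dihydro-2H-pyran-5-carboxylate | COC(=O)C1=CO[C@@H](C)[C@H](COCc2ccc(OC)cc2)[C@H]1CC(=O)OCCc1ccc(O[Si](C)(C)C(C)(C)C)c(O[Si](C)(C)C(C)(C)C)c1
A5 | alternative 2 | dibromo(2,2'-bipyridine)nickel, NiBr2(bipy) | Br[Ni]Br.c1ccc(-c2ccccn2)nc1
A6 | alternative 3 | 5-(2-{3,4-bis[(tert-butyldimethylsilyl)oxy]phenyl}ethyl) 1-methyl (3E)-2-(hydroxymethylidene)pent-3-enedioate | COC(=O)C(=CO)/C=C/C(=O)OCCc1ccc(O[Si](C)(C)C(C)(C)C)c(O[Si](C)(C)C(C)(C)C)c1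
A7 | alternative 3 | (E)-but-2-enal | C/C=C/C=O
A8 | alternative 3 | methyl (2S,3R,4R)-4-[2-(2-{3,4-bis[(tert-butyldimethylsilyl)oxy]phenyl}ethoxy)-2-oxoethyl]-3-formyl-2-methyl-3,4-dihydro-2H-pyran-5-carboxylate | COC(=O)C1=CO[C@@H](C)[C@H](C=O)[C@H]1CC(=O)OCCc1ccc(O[Si](C)(C)C(C)(C)C)c(O[Si](C)(C)C(C)(C)C)c1
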